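**Retrosynthetic overview**
- The target is 2-(3-hydroxy-4,5-dimethoxyphenyl)-6,7,8-trimethoxychromen-4-one. The ring B phenol is carried as a benzyl ether and freed last.
- Ring C is closed second, by 6-endo addition of the C8a hydroxyl to an aryl ynone. The ynone comes from a ring B lithium acetylide and a ring A salicylaldehyde (future C4), followed by oxidation.
- Ring A is made first, by Dötz benzannulation of a (1,2-dimethoxyvinyl)(methoxy)carbene complex of chromium, 3,3-diethoxypropyne and one CO ligand, forming C5–C6, C4a–C8a and C8–C8a.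
- Feature: in ring A the C6 methoxyl lies para to the oxygen-bearing C8a, C5 is a free CH, and C7 and C8 carry two adjacent methoxyls. This 4-methoxyphenol pattern is what a carbene benzannulation delivers, with C7/C8 coming from a dimethoxyvinyl group and C4 from the alkyne substituent.
- The carbene complex comes from 1,1,2-trimethoxyethane and Cr(CO)6; the ring B alkyne from 3-hydroxy-4,5-dimethoxybenzaldehyde.

Key step: step 3

Assumption: the Z isomer of 1,2-dimethoxyethene is carried through. Alkene geometry is lost when ring A becomes aromatic, so any E content should affect the rate of step 3 but not its product. Alcohol 15 is racemic and its stereocentre is removed in step 8; the target has no stereocentre.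

**Route**

Step 1
Reactants: 1 1,1,2-trimethoxyethane
Product: 2 (Z)-1,2-dimethoxyethene
Conditions: TMSOTf, i-Pr2NEt, CH2Cl2, −20 °C to rt; distil; cat. Hg(OAc)2, rt; redistil
Reagents that add atoms: none
Why: Gassman-type acetal-to-enol-ether elimination, in which TMSOTf ionises the acetal to an oxocarbenium ion that the hindered amine deprotonates, followed by Hg(OAc)2-catalysed equilibration toward the Z isomer, the more stable one for 1,2-dialkoxyethenes.

Step 2
Reactants: 2 (Z)-1,2-dimethoxyethene; 3 chromium hexacarbonyl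
Product: 6 pentacarbonyl[(Z)-1,2,3-trimethoxyprop-2-en-1-ylidene]chromium, via (Z)-1,2-dimethoxyvinyllithium 4 (not isolated), via lithium acylchromate 5 (not isolated)
Conditions: t-BuLi, THF, −78 °C; Cr(CO)6, −78 to 0 °C; then Me3OBF4, CH2Cl2, 0 °C
Reagents that add atoms: trimethyloxonium tetrafluoroborate C[O+](C)C.F[B-](F)(F)F; tert-butyllithium CC(C)(C)[Li] (lithium of intermediates 4 and 5 only)
Why: Alpha-lithiation of an enol ether with retention of alkene geometry followed by the Fischer carbene synthesis (addition of the vinyllithium to a CO ligand, then O-methylation of the acylate); the low temperature should keep the vinyllithium from losing LiOMe.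

Step 3
Reactants: 6 pentacarbonyl[(Z)-1,2,3-trimethoxyprop-2-en-1-ylidene]chromium; 7 3,3-diethoxyprop-1-yne
Product: 9 2-(diethoxymethyl)-4,5,6-trimethoxyphenol, via arene tricarbonylchromium complex 8 (not isolated)
Conditions: THF (degassed), 55 °C, Ar; then air, EtOAc, rt
Reagents that add atoms: none
Why: Dötz benzannulation of an alkenyl(methoxy)carbene complex of chromium with a terminal alkyne, a well-used reaction type that also tolerates alpha-alkoxyalkenyl complexes made from lithiated enol ethers (only this acyclic trioxygenated complex lacks direct precedent). Thermal loss of a cis CO ligand from 6 lets 7 bind and insert into the Cr=C bond with its CH terminus joining the carbene carbon (C5–C6), and CO then inserts at the acetal-bearing carbon (C4a–C8a) to give a chromium-bound dienylketene. Ring A closes by six-electron electrocyclisation of the ketene carbon onto the methoxy-bearing vinyl terminus (C8–C8a), eased by the Z geometry of 6, which turns that methoxyl outward, and enolisation of the cyclohexadienone gives the Cr(CO)3-bound phenol 8. The selectivity required is the regiochemistry of alkyne insertion, and the size difference between H and CH(OEt)2 on the terminal alkyne secures it by placing the substituted carbon next to the CO-derived carbon, so the future C4 lies ortho to the C8a hydroxyl. No stereocentre is formed. Air removes the Cr(CO)3 group from 8 under conditions too mild to take the hydroquinone monoether on to a quinone, and THF as solvent favours the phenol over cyclobutenone or furan products.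

Step 4
Reactants: 9 2-(diethoxymethyl)-4,5,6-trimethoxyphenol
Product: 10 2-hydroxy-3,4,5-trimethoxybenzaldehyde
Conditions: 1 M HCl, THF, rt
Reagents that add atoms: water O
Why: Acid-catalysed acetal hydrolysis, fast for an electron-rich benzylic acetal and harmless to the aryl methyl ethers.

Step 5
Reactants: 11 3-hydroxy-4,5-dimethoxybenzaldehyde
Product: 12 3-(benzyloxy)-4,5-dimethoxybenzaldehyde
Conditions: BnBr, K2CO3, DMF, rt
Reagents that add atoms: benzyl bromide BrCc1ccccc1
Why: Williamson ether synthesis on the only phenol; the benzyl ether should survive the base, organolithium and MnO2 steps and leave by hydrogenolysis at the end.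

Step 6
Reactants: 12 3-(benzyloxy)-4,5-dimethoxybenzaldehyde
Product: 13 1-(benzyloxy)-5-ethynyl-2,3-dimethoxybenzene
Conditions: dimethyl (1-diazo-2-oxopropyl)phosphonate, K2CO3, MeOH, rt
Reagents that add atoms: dimethyl (1-diazo-2-oxopropyl)phosphonate CC(=O)C(=[N+]=[N-])P(=O)(OC)OC
Why: Ohira–Bestmann variant of the Seyferth–Gilbert homologation, in which the diazomethylphosphonate anion made in situ adds to the aldehyde and the resulting diazoalkene loses N2 with a 1,2-shift to give the terminal alkyne.

Step 7
Reactants: 13 1-(benzyloxy)-5-ethynyl-2,3-dimethoxybenzene; 10 2-hydroxy-3,4,5-trimethoxybenzaldehyde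
Product: 15 2-{3-[3-(benzyloxy)-4,5-dimethoxyphenyl]-1-hydroxyprop-2-yn-1-yl}-4,5,6-trimethoxyphenol (racemic), via lithium acetylide 14 (not isolated)
Conditions: 13 (2.3 equiv), n-BuLi (2.2 equiv), THF, −78 °C; then 10, −78 to 0 °C; aq NH4Cl
Reagents that add atoms: n-butyllithium CCCC[Li] (lithium of intermediate 14 only)
Why: Acetylide 1,2-addition to an aldehyde, in which the first equivalent of 14 only deprotonates the phenol (returning recoverable 13) and the second adds to the lithium phenoxide aldehyde; the carbinol stereocentre forms racemic and is erased in step 8.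

Step 8
Reactants: 15 2-{3-[3-(benzyloxy)-4,5-dimethoxyphenyl]-1-hydroxyprop-2-yn-1-yl}-4,5,6-trimethoxyphenol
Product: 16 3-[3-(benzyloxy)-4,5-dimethoxyphenyl]-1-(2-hydroxy-3,4,5-trimethoxyphenyl)prop-2-yn-1-one
Conditions: MnO2 (activated, excess), CH2Cl2, rt
Reagents that add atoms: none
Why: MnO2 oxidation of a benzylic-propargylic alcohol, selective under neutral conditions that should leave the phenol, the aryl ethers and the alkyne untouched.

Step 9
Reactants: 16 3-[3-(benzyloxy)-4,5-dimethoxyphenyl]-1-(2-hydroxy-3,4,5-trimethoxyphenyl)prop-2-yn-1-one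
Product: 17 2-[3-(benzyloxy)-4,5-dimethoxyphenyl]-6,7,8-trimethoxy-4H-chromen-4-one
Conditions: K2CO3, acetone, reflux
Reagents that add atoms: none
Why: Base-mediated 6-endo-dig oxa-Michael addition of the phenoxide to the ynone beta-carbon, the mode favoured over 5-exo (aurone) closure with K2CO3 in an aprotic solvent, followed by protonation of the allenolate to the 4-pyranone of ring C.

Step 10
Reactants: 17 2-[3-(benzyloxy)-4,5-dimethoxyphenyl]-6,7,8-trimethoxy-4H-chromen-4-one
Product: 18 2-(3-hydroxy-4,5-dimethoxyphenyl)-6,7,8-trimethoxy-4H-chromen-4-one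
Conditions: H2 (1 atm), Pd/C, EtOAc–MeOH, rt
Reagents that add atoms: none
Why: Catalytic hydrogenolysis of a benzyl aryl ether, stopped after one equivalent of hydrogen so that the C2–C3 double bond of the chromone is kept.

**Compound list**
1 | 1,1,2-trimethoxyethane | COCC(OC)OC | starting material
2 | (Z)-1,2-dimethoxyethene | CO/C=C\OC | intermediate
3 | chromium hexacarbonyl | [Cr].[C-]#[O+].[C-]#[O+].[C-]#[O+].[C-]#[O+].[C-]#[O+].[C-]#[O+] | starting material
4 | (Z)-1,2-dimethoxyvinyllithium | CO/C=C(\OC)[Li] | intermediate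
5 | lithium pentacarbonyl[(Z)-2,3-dimethoxyprop-2-enoyl]chromate | CO/C=C(/C([O-])=[Cr])OC.[Li+].[C-]#[O+].[C-]#[O+].[C-]#[O+].[C-]#[O+].[C-]#[O+] | intermediate
6 | pentacarbonyl[(Z)-1,2,3-trimethoxyprop-2-en-1-ylidene]chromium | CO/C=C(/C(OC)=[Cr])OC.[C-]#[O+].[C-]#[O+].[C-]#[O+].[C-]#[O+].[C-]#[O+] | intermediate
7 | 3,3-diethoxyprop-1-yne | C#CC(OCC)OCC | starting material
8 | tricarbonyl[η6-2-(diethoxymethyl)-4,5,6-trimethoxyphenol]chromium | CCOC(OCC)c1cc(OC)c(OC)c(OC)c1O.[Cr].[C-]#[O+].[C-]#[O+].[C-]#[O+] | intermediate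
9 | 2-(diethoxymethyl)-4,5,6-trimethoxyphenol | CCOC(OCC)c1cc(OC)c(OC)c(OC)c1O | intermediate
10 | 2-hydroxy-3,4,5-trimethoxybenzaldehyde | O=Cc1cc(OC)c(OC)c(OC)c1O | intermediate
11 | 3-hydroxy-4,5-dimethoxybenzaldehyde | COc1cc(C=O)cc(O)c1OC | starting material
12 | 3-(benzyloxy)-4,5-dimethoxybenzaldehyde | COc1cc(C=O)cc(OCc2ccccc2)c1OC | intermediate
13 | 1-(benzyloxy)-5-ethynyl-2,3-dimethoxybenzene | COc1cc(C#C)cc(OCc2ccccc2)c1OC | intermediate
14 | lithium [3-(benzyloxy)-4,5-dimethoxyphenyl]acetylide | COc1cc(C#C[Li])cc(OCc2ccccc2)c1OC | intermediate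
15 | 2-{3-[3-(benzyloxy)-4,5-dimethoxyphenyl]-1-hydroxyprop-2-yn-1-yl}-4,5,6-trimethoxyphenol (racemic) | COc1cc(C#CC(O)c2cc(OC)c(OC)c(OC)c2O)cc(OCc2ccccc2)c1OC | intermediate
16 | 3-[3-(benzyloxy)-4,5-dimethoxyphenyl]-1-(2-hydroxy-3,4,5-trimethoxyphenyl)prop-2-yn-1-one | COc1cc(C#CC(=O)c2cc(OC)c(OC)c(OC)c2O)cc(OCc2ccccc2)c1OC | intermediate
17 | 2-[3-(benzyloxy)-4,5-dimethoxyphenyl]-6,7,8-trimethoxy-4H-chromen-4-one | COc1cc(-c2cc(=O)c3cc(OC)c(OC)c(OC)c3o2)cc(OCc2ccccc2)c1OC | intermediate
18 | 2-(3-hydroxy-4,5-dimethoxyphenyl)-6,7,8-trimethoxy-4H-chromen-4-one | COc1cc(-c2cc(=O)c3cc(OC)c(OC)c(OC)c3o2)cc(O)c1OC | target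

**Step count**
Total: 10 steps. Longest linear sequence: 8 steps (steps 1, 2, 3, 4, 7, 8, 9, 10); steps 5 and 6 form the ring B branch.

**Steps most likely to fail**

1. Step 3. The donor-rich, push–pull carbene complex may lose CO too slowly, or the vinylketene may divert to cyclobutenone, furan or cyclopentenone formation instead of electrocyclising. Fallback (squarate route to the same ring A aldehyde): it sets out from alkyne 7. Its lithium acetylide (n-BuLi, THF, −78 °C) is added to commercial dimethyl squarate to give 4-(3,3-diethoxyprop-1-yn-1-yl)-4-hydroxy-2,3-dimethoxycyclobut-2-en-1-one F1. Moore thermolysis in refluxing p-xylene should open F1 to an enynylketene that recloses with hydrogen transfer to 5-(diethoxymethyl)-2,3-dimethoxy-1,4-benzoquinone F2. Na2S2O4 reduces F2 to 2-(diethoxymethyl)-5,6-dimethoxybenzene-1,4-diol F3, and dilute HCl hydrolyses the acetal to 2,5-dihydroxy-3,4-dimethoxybenzaldehyde F4. One equivalent of MeI with K2CO3 in acetone under argon should methylate the 5-hydroxyl, which is not hydrogen-bonded to the aldehyde, and the fallback returns to the route at 10.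

2. Step 2. The vinyllithium 4 has lithium trans to the beta-methoxyl and may eliminate LiOMe to methoxyacetylene before it adds to the poorly soluble Cr(CO)6; lithiation may also be incomplete at −78 °C. Fallback (acyl chloride plus pentacarbonylchromate dianion, no vinyllithium): it sets out from chromium hexacarbonyl 3 and commercial methyl methoxyacetate. Formylation of the ester with methyl formate and NaH, then O-methylation of the enolate with Me2SO4, gives methyl (Z)-2,3-dimethoxyprop-2-enoate F5. LiOH saponification gives (Z)-2,3-dimethoxyprop-2-enoic acid F6, and 1-chloro-N,N,2-trimethylpropenylamine converts it under neutral conditions to (Z)-2,3-dimethoxyprop-2-enoyl chloride F7. Separately, 3 is reduced with potassium graphite KC8 in THF to dipotassium pentacarbonylchromate K2Cr(CO)5 F8. F8 is acylated by F7 to potassium pentacarbonyl[(Z)-2,3-dimethoxyprop-2-enoyl]chromate F9, and O-methylation with Me3OBF4 returns to the route at 6.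

3. Step 8. With the electron-rich phenol free, oxidation of the aromatic ring or ionisation of the ortho-hydroxybenzylic alcohol to an ortho-quinone methide may compete with alcohol oxidation; the same free phenol may also make the addition in step 7 sluggish. Fallback (mask the ring A phenol through both steps): it sets out from 10. MOMCl and i-Pr2NEt give 3,4,5-trimethoxy-2-(methoxymethoxy)benzaldehyde F10. Addition of 1.2 equivalents of acetylide 14 gives 3-[3-(benzyloxy)-4,5-dimethoxyphenyl]-1-[3,4,5-trimethoxy-2-(methoxymethoxy)phenyl]prop-2-yn-1-ol F11, and MnO2 oxidises it to 3-[3-(benzyloxy)-4,5-dimethoxyphenyl]-1-[3,4,5-trimethoxy-2-(methoxymethoxy)phenyl]prop-2-yn-1-one F12. HCl in MeOH removes the MOM group and the fallback returns to the route at 16.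

**Further compounds**
F1 | step 3 | 4-(3,3-diethoxyprop-1-yn-1-yl)-4-hydroxy-2,3-dimethoxycyclobut-2-en-1-one (racemic) | CCOC(OCC)C#CC1(O)C(OC)=C(OC)C1=O
F2 | step 3 | 5-(diethoxymethyl)-2,3-dimethoxy-1,4-benzoquinone | CCOC(OCC)C1=CC(=O)C(OC)=C(OC)C1=O
F3 | step 3 | 2-(diethoxymethyl)-5,6-dimethoxybenzene-1,4-diol | CCOC(OCC)c1cc(O)c(OC)c(OC)c1O
F4 | step 3 | 2,5-dihydroxy-3,4-dimethoxybenzaldehyde | O=Cc1cc(O)c(OC)c(OC)c1O
F5 | step 2 | methyl (Z)-2,3-dimethoxyprop-2-enoate | CO/C=C(\OC)C(=O)OC
F6 | step 2 | (Z)-2,3-dimethoxyprop-2-enoic acid | CO/C=C(\OC)C(=O)O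
F7 | step 2 | (Z)-2,3-dimethoxyprop-2-enoyl chloride | CO/C=C(\OC)C(=O)Cl
F8 | step 2 | dipotassium pentacarbonylchromate K2Cr(CO)5 | [K+].[K+].[Cr-2].[C-]#[O+].[C-]#[O+].[C-]#[O+].[C-]#[O+].[C-]#[O+]
F9 | step 2 | potassium pentacarbonyl[(Z)-2,3-dimethoxyprop-2-enoyl]chromate | CO/C=C(/C([O-])=[Cr])OC.[K+].[C-]#[O+].[C-]#[O+].[C-]#[O+].[C-]#[O+].[C-]#[O+]
F10 | step 8 | 3,4,5-trimethoxy-2-(methoxymethoxy)benzaldehyde | COCOc1c(C=O)cc(OC)c(OC)c1OC
F11 | step 8 | 3-[3-(benzyloxy)-4,5-dimethoxyphenyl]-1-[3,4,5-trimethoxy-2-(methoxymethoxy)phenyl]prop-2-yn-1-ol (racemic) | COCOc1c(C(O)C#Cc2cc(OC)c(OC)c(OCc3ccccc3)c2)cc(OC)c(OC)c1OC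
F12 | step 8 | 3-[3-(benzyloxy)-4,5-dimethoxyphenyl]-1-[3,4,5-trimethoxy-2-(methoxymethoxy)phenyl]prop-2-yn-1-one | COCOc1c(C(=O)C#Cc2cc(OC)c(OC)c(OCc3ccccc3)c2)cc(OC)c(OC)c1OC
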